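**Plan**

- Numbering used throughout: C1 is the ring carbon that carries C7 (the CH2OBz carbon), the diene is C1=C2–C3=C4, C5 bears the benzoate and C6 the free hydroxyl; the target is the trans-(5R,6R) isomer.
- Retrosynthesis: the C7 benzoate is removed and C7 raised to an aldehyde, C1=C2 is reopened by putting a benzoate back on C2 (reverse β-elimination), the C6–O bond is traded for a C6–B bond, and the resulting cyclohexene is cut at C1–C2 and C5–C6.
- Enabling feature: in the one carbocycle, C3=C4 sits between C5, which still holds an acyloxy group, and C2, which can have held one, while C1 (with formyl-level C7) adjoins heteroatom-bearing C6. C2–C5 is therefore the imprint of a 1,4-diacyloxybuta-1,3-diene and C7–C1–C6 that of a β-heteroatom-substituted acrolein.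
- Forward order: diene 4 (one step) and boryl enal 8 (two steps) are made separately and united in step 4, which builds the only ring; C–B oxidation with β-elimination, carbonyl reduction and primary benzoylation then finish the target.
- Stereochemistry: the C5/C6 trans relationship comes from endo addition of the E-dienophile to the E,E-diene followed by stereoretentive C–B oxidation; the absolute configuration comes from the (5S)-imidazolidinone catalyst; the C1 and C2 centres exist only transiently.

Key step: step 4

Assumption: diacetate 1 is purchased as the pure E,E isomer, and the catalyst (5S)-5-benzyl-2,2,3-trimethylimidazolidin-4-one hydrochloride (CN1C(=O)[C@H](Cc2ccccc2)NC1(C)C.Cl) is a commercial reagent.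

Remark: the C5 descriptor is S in boronate 11 and R from 12 onward only because C6 changes from boron- to oxygen-substituted (CIP priority); no bond at C5 is broken.

**Route**

Step 1
Reactants: 1 (1E,3E)-buta-1,3-diene-1,4-diyl diacetate; 2 benzoyl chloride
Product: 4 (1E,3E)-buta-1,3-diene-1,4-diyl dibenzoate, via dipotassium dienediolate 3 (not isolated)
Conditions: KOt-Bu (2.1 equiv), THF, −78 °C; then BzCl (2.2 equiv), −78 °C → 0 °C
Reagents that add atoms: benzoyl chloride (compound 2), O=C(Cl)c1ccccc1
Why: Alkoxide cleavage of enol acetates gives potassium enolates with retention of alkene geometry (tert-butyl acetate is the inert co-product), and O-acylation of such hard aldehyde enolates by an acid chloride is the normal course, so this enol ester transacylation should carry the E,E geometry of 1 into 4 without creating any stereocentre.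

Step 2
Reactants: 5 3,3-diethoxyprop-1-yne; 6 pinacolborane (4,4,5,5-tetramethyl-1,3,2-dioxaborolane)
Product: 7 (E)-2-(3,3-diethoxyprop-1-en-1-yl)-4,4,5,5-tetramethyl-1,3,2-dioxaborolane
Conditions: HBpin (1.1 equiv), Cp2Zr(H)Cl (5 mol%), Et3N (10 mol%), neat, 60 °C
Reagents that add atoms: pinacolborane (compound 6), CC1(C)OBOC1(C)C
Why: Zirconocene hydride-catalysed hydroboration of a terminal alkyne with pinacolborane is a syn, anti-Markovnikov addition that gives the (E)-alkenylboronate, and the acetal is inert to it.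

Step 3
Reactants: 7 (E)-2-(3,3-diethoxyprop-1-en-1-yl)-4,4,5,5-tetramethyl-1,3,2-dioxaborolane
Product: 8 (2E)-3-(4,4,5,5-tetramethyl-1,3,2-dioxaborolan-2-yl)prop-2-enal
Conditions: p-TsOH·H2O (5 mol%), acetone/H2O (10:1), rt
Reagents that add atoms: water, O
Why: Acid-catalysed acetal hydrolysis unmasks the aldehyde, while the pinacol boronate and the E alkene tolerate dilute aqueous acid, and the enal is used promptly.

Step 4
Reactants: 4 (1E,3E)-buta-1,3-diene-1,4-diyl dibenzoate; 8 (2E)-3-(4,4,5,5-tetramethyl-1,3,2-dioxaborolan-2-yl)prop-2-enal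
Product: 11 (1R,2S,5S,6R)-2,5-bis(benzoyloxy)-6-(4,4,5,5-tetramethyl-1,3,2-dioxaborolan-2-yl)cyclohex-3-ene-1-carbaldehyde, via enal iminium chloride 9 (not isolated), via cycloadduct iminium chloride 10 (not isolated)
Conditions: 4 (1.5 equiv), (5S)-5-benzyl-2,2,3-trimethylimidazolidin-4-one·HCl (20 mol%), MeNO2/H2O (95:5), 1 M, 0 °C → rt
Reagents that add atoms: none
Why: Proposed new method: the secondary amine salt condenses reversibly with enal 8 to the (E)-iminium ion 9, whose lowered LUMO should engage the s-cis conformer of diene 4 in a concerted, asynchronous normal-demand [4+2] cycloaddition that forms C1–C2 and C5–C6, after which hydrolysis of the cycloadduct iminium ion 10 releases aldehyde 11 and returns the catalyst. The closest known reaction type is the imidazolidinone-catalysed Diels–Alder reaction of acrolein with 1-acyloxybutadienes, supported by thermal cycloadditions of 3-borylacrylic dienophiles; what is new is the union of a β-boryl enal with a 1,4-diacyloxydiene under iminium catalysis, which is reasonable because the boryl group leaves the iminium LUMO low and the acyloxy groups keep the diene HOMO high. The one ring, the six-membered carbocycle C1–C6, closes by intermolecular [4+2] annulation in which both new bonds are made suprafacially on each partner. C2 and C5 should end up cis because the E,E geometry of the diene is transferred suprafacially, C1 and C6 trans because the E geometry of the dienophile is retained, C1 cis to both benzoates because the iminium group takes the endo position through secondary orbital overlap (boron is then exo and trans to the C5 benzoate), and the absolute sense of all four centres is set by the benzyl group of the catalyst, which covers the re face of the iminium α-carbon so that the diene bonds to the si face of C1 and the re face of C6. The step needs endo and π-facial selectivity but no regioselectivity, since the constitutionally symmetric diene gives the same adduct in either orientation, and carbocycle formation is favoured over the hetero-Diels–Alder mode of the enal because iminium formation removes the C=O group.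

Step 5
Reactants: 11 (1R,2S,5S,6R)-2,5-bis(benzoyloxy)-6-(4,4,5,5-tetramethyl-1,3,2-dioxaborolan-2-yl)cyclohex-3-ene-1-carbaldehyde
Product: 13 (5R,6R)-5-(benzoyloxy)-6-hydroxycyclohexa-1,3-diene-1-carbaldehyde, via hydroxy aldehyde 12 (not isolated)
Conditions: NaBO3·4H2O (3 equiv), THF/H2O (1:1), 0 °C → rt; extraction; then Et3N (1.5 equiv), CH2Cl2, 0 °C
Reagents that add atoms: sodium perborate (NaBO3·4H2O, drawn as its peroxoborate dimer), [Na+].[Na+].O[B-]1(O)OO[B-](O)(O)OO1
Why: Perborate oxidation of the secondary alkyl pinacol boronate proceeds by 1,2-migration of C6 from boron to oxygen with retention, so the C6 hydroxyl is trans to the C5 benzoate, and the following amine-mediated E1cB elimination should expel only the C2 benzoate, the one acyloxy group β to the formyl group (the C6 hydroxyl is a far poorer leaving group and the C5 benzoate is not β), which creates C1=C2 in conjugation, erases the C1 and C2 centres and leaves C5 and C6 untouched.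

Step 6
Reactants: 13 (5R,6R)-5-(benzoyloxy)-6-hydroxycyclohexa-1,3-diene-1-carbaldehyde
Product: 14 (1R,6R)-6-hydroxy-5-(hydroxymethyl)cyclohexa-2,4-dien-1-yl benzoate
Conditions: NaBH4 (1.0 equiv), CeCl3·7H2O (1.1 equiv), MeOH, −78 °C → −40 °C
Reagents that add atoms: none
Why: Luche reduction, in which borohydride in methanol with cerium trichloride adds hydride 1,2 to the conjugated aldehyde, should leave the diene, the benzoate and both ring stereocentres unchanged and creates no new stereocentre.

Step 7
Reactants: 14 (1R,6R)-6-hydroxy-5-(hydroxymethyl)cyclohexa-2,4-dien-1-yl benzoate; 2 benzoyl chloride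
Product: 15 [(5R,6R)-5-(benzoyloxy)-6-hydroxycyclohexa-1,3-dien-1-yl]methyl benzoate (CNP0113836.1)
Conditions: BzCl (1.05 equiv), 2,4,6-collidine (3 equiv), CH2Cl2, −40 °C → −20 °C
Reagents that add atoms: benzoyl chloride (compound 2), O=C(Cl)c1ccccc1
Why: Kinetically controlled acylation with an acid chloride and a hindered pyridine base at low temperature differentiates the unhindered primary allylic hydroxyl from the secondary C6 hydroxyl, which is flanked by the C5 benzoate and the ring, so one equivalent of benzoyl chloride should esterify the C7 oxygen only, and no stereocentre is affected.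

**Compound list**

1 | (1E,3E)-buta-1,3-diene-1,4-diyl diacetate | CC(=O)O/C=C/C=C/OC(C)=O | starting material
2 | benzoyl chloride | O=C(Cl)c1ccccc1 | starting material
3 | dipotassium (1E,3E)-buta-1,3-diene-1,4-diolate | [K+].[K+].[O-]/C=C/C=C/[O-] | intermediate
4 | (1E,3E)-buta-1,3-diene-1,4-diyl dibenzoate | O=C(O/C=C/C=C/OC(=O)c1ccccc1)c1ccccc1 | intermediate
5 | 3,3-diethoxyprop-1-yne | C#CC(OCC)OCC | starting material
6 | pinacolborane (4,4,5,5-tetramethyl-1,3,2-dioxaborolane) | CC1(C)OBOC1(C)C | starting material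
7 | (E)-2-(3,3-diethoxyprop-1-en-1-yl)-4,4,5,5-tetramethyl-1,3,2-dioxaborolane | CCOC(OCC)/C=C/B1OC(C)(C)C(C)(C)O1 | intermediate
8 | (2E)-3-(4,4,5,5-tetramethyl-1,3,2-dioxaborolan-2-yl)prop-2-enal | O=C/C=C/B1OC(C)(C)C(C)(C)O1 | intermediate
9 | enal iminium chloride: N1-iminium ion of 8 with (5S)-5-benzyl-2,2,3-trimethylimidazolidin-4-one, E at C=N (chain syn to C5 of the heterocycle), E at C=C | CN1C(=O)[C@H](Cc2ccccc2)/[N+](=C\C=C\B2OC(C)(C)C(C)(C)O2)C1(C)C.[Cl-] | intermediate
10 | cycloadduct iminium chloride: N1-iminium ion of aldehyde 11 with the same (5S)-imidazolidinone, ring stereocentres as in 11, E at C=N | CN1C(=O)[C@H](Cc2ccccc2)/[N+](=C\[C@H]2[C@@H](OC(=O)c3ccccc3)C=C[C@@H](OC(=O)c3ccccc3)[C@@H]2B4OC(C)(C)C(C)(C)O4)C1(C)C.[Cl-] | intermediate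
11 | (1R,2S,5S,6R)-2,5-bis(benzoyloxy)-6-(4,4,5,5-tetramethyl-1,3,2-dioxaborolan-2-yl)cyclohex-3-ene-1-carbaldehyde (CHO and both OBz cis, boron trans to them) | O=C[C@H]1[C@@H](OC(=O)c2ccccc2)C=C[C@@H](OC(=O)c2ccccc2)[C@@H]1B2OC(C)(C)C(C)(C)O2 | intermediate
12 | (1R,2S,5R,6R)-2,5-bis(benzoyloxy)-6-hydroxycyclohex-3-ene-1-carbaldehyde | O=C[C@H]1[C@@H](OC(=O)c2ccccc2)C=C[C@@H](OC(=O)c2ccccc2)[C@@H]1O | intermediate
13 | (5R,6R)-5-(benzoyloxy)-6-hydroxycyclohexa-1,3-diene-1-carbaldehyde | O=CC1=CC=C[C@@H](OC(=O)c2ccccc2)[C@@H]1O | intermediate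
14 | (1R,6R)-6-hydroxy-5-(hydroxymethyl)cyclohexa-2,4-dien-1-yl benzoate | OCC1=CC=C[C@@H](OC(=O)c2ccccc2)[C@@H]1O | intermediate
15 | [(5R,6R)-5-(benzoyloxy)-6-hydroxycyclohexa-1,3-dien-1-yl]methyl benzoate | O=C(OCC1=CC=C[C@@H](OC(=O)c2ccccc2)[C@@H]1O)c1ccccc1 | target

**Summary**

Total step count: 7 (step 1 for the diene, steps 2–3 for the enal, steps 4–7 after their union).
Longest linear sequence: 6 steps (5 → 7 → 8 → 11 → 13 → 14 → 15).

**Steps most likely to fail**

1. Step 4. The cycloaddition of a 1,4-disubstituted diene with a β-substituted iminium ion may be slow. That leaves time for loss of the alkenyl boron group, for amine-triggered expulsion of benzoate from the adduct through its enamine, or for incomplete endo and facial control.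
Fallback (known auxiliary-controlled Lewis acid Diels–Alder chemistry), setting out from 8 and 4 and returning at 11: enal 8 is oxidised under Pinnick conditions (NaClO2, NaH2PO4, 2-methylbut-2-ene, t-BuOH/H2O) to (E)-3-(4,4,5,5-tetramethyl-1,3,2-dioxaborolan-2-yl)prop-2-enoic acid F1. F1 is N-acylated onto (S)-4-benzyl-1,3-oxazolidin-2-one (pivaloyl chloride, Et3N, LiCl, THF) to give (4S)-4-benzyl-3-[(E)-3-(pinacolboryl)prop-2-enoyl]-1,3-oxazolidin-2-one F2. Cycloaddition of F2 with diene 4 promoted by Et2AlCl (CH2Cl2, −78 → −20 °C) should proceed through the chelated s-cis imide, whose benzyl group blocks the same face of C1 as the amine catalyst does, with the imide carbonyl endo, to give (4S)-4-benzyl-3-{[(1R,2S,5S,6R)-2,5-bis(benzoyloxy)-6-(pinacolboryl)cyclohex-3-en-1-yl]carbonyl}-1,3-oxazolidin-2-one F3. Reduction with LiBH4 (THF/MeOH, 0 °C) releases the auxiliary and gives [(1S,2S,5S,6R)-2,5-bis(benzoyloxy)-6-(pinacolboryl)cyclohex-3-en-1-yl]methanol F4, and Dess–Martin oxidation (CH2Cl2, NaHCO3, 0 °C) returns aldehyde 11.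

2. Step 5. The β-oxygenated aldehyde may degrade under the oxidising, mildly basic medium: retro-aldol ring opening, oxidation of the formyl group, elimination before oxidation (which gives an allylic boronate able to transpose), or aromatisation by loss of water from the hydroxy dienal.
Fallback, setting out from 11 and returning at 12: the aldehyde is masked first with HC(OMe)3 and PPTS in MeOH as (1R,2S,5S,6R)-2,5-bis(benzoyloxy)-1-(dimethoxymethyl)-6-(pinacolboryl)cyclohex-3-ene F5. The C–B bond is then oxidised (NaBO3·4H2O, THF/H2O) on a substrate without a free carbonyl to give (1R,2S,5R,6R)-2,5-bis(benzoyloxy)-1-(dimethoxymethyl)-6-hydroxycyclohex-3-ene F6. Acetal hydrolysis (PPTS, acetone/H2O) in the absence of oxidant and base delivers 12, which is treated at once with Et3N as in step 5 to reach 13.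

3. Step 7. Over-acylation at the C6 oxygen, or base-promoted 1,2-migration of the C5 benzoate onto the C6 oxygen in the free diol during steps 6 and 7, would erode the regiochemical integrity of the ester pattern.
Fallback, setting out from 13 and returning at 15: the C6 hydroxyl is silylated (TESOTf, 2,6-lutidine, CH2Cl2, −78 °C) to give (5R,6R)-5-(benzoyloxy)-6-[(triethylsilyl)oxy]cyclohexa-1,3-diene-1-carbaldehyde F7. Luche reduction (NaBH4, CeCl3·7H2O, MeOH, −78 °C) gives (1R,6R)-5-(hydroxymethyl)-6-[(triethylsilyl)oxy]cyclohexa-2,4-dien-1-yl benzoate F8. Its only hydroxyl is benzoylated (BzCl, pyridine, DMAP cat., CH2Cl2, 0 °C) to give {(5R,6R)-5-(benzoyloxy)-6-[(triethylsilyl)oxy]cyclohexa-1,3-dien-1-yl}methyl benzoate F9, and desilylation with HF·pyridine (THF/pyridine, 0 °C) gives 15.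

Further compounds
F1 | step 4 | (E)-3-(4,4,5,5-tetramethyl-1,3,2-dioxaborolan-2-yl)prop-2-enoic acid | OC(=O)/C=C/B1OC(C)(C)C(C)(C)O1
F2 | step 4 | (4S)-4-benzyl-3-[(E)-3-(4,4,5,5-tetramethyl-1,3,2-dioxaborolan-2-yl)prop-2-enoyl]-1,3-oxazolidin-2-one | O=C(/C=C/B1OC(C)(C)C(C)(C)O1)N4[C@@H](Cc3ccccc3)COC4=O
F3 | step 4 | (4S)-4-benzyl-3-{[(1R,2S,5S,6R)-2,5-bis(benzoyloxy)-6-(4,4,5,5-tetramethyl-1,3,2-dioxaborolan-2-yl)cyclohex-3-en-1-yl]carbonyl}-1,3-oxazolidin-2-one | O=C([C@H]1[C@@H](OC(=O)c2ccccc2)C=C[C@@H](OC(=O)c2ccccc2)[C@@H]1B3OC(C)(C)C(C)(C)O3)N4[C@@H](Cc5ccccc5)COC4=O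
F4 | step 4 | [(1S,2S,5S,6R)-2,5-bis(benzoyloxy)-6-(4,4,5,5-tetramethyl-1,3,2-dioxaborolan-2-yl)cyclohex-3-en-1-yl]methanol | OC[C@H]1[C@@H](OC(=O)c2ccccc2)C=C[C@@H](OC(=O)c2ccccc2)[C@@H]1B3OC(C)(C)C(C)(C)O3
F5 | step 5 | (1R,2S,5S,6R)-2,5-bis(benzoyloxy)-1-(dimethoxymethyl)-6-(4,4,5,5-tetramethyl-1,3,2-dioxaborolan-2-yl)cyclohex-3-ene (dimethyl acetal of 11) | COC(OC)[C@H]1[C@@H](OC(=O)c2ccccc2)C=C[C@@H](OC(=O)c2ccccc2)[C@@H]1B3OC(C)(C)C(C)(C)O3
F6 | step 5 | (1R,2S,5R,6R)-2,5-bis(benzoyloxy)-1-(dimethoxymethyl)-6-hydroxycyclohex-3-ene (dimethyl acetal of 12) | COC(OC)[C@H]1[C@@H](OC(=O)c2ccccc2)C=C[C@@H](OC(=O)c2ccccc2)[C@@H]1O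
F7 | step 7 | (5R,6R)-5-(benzoyloxy)-6-[(triethylsilyl)oxy]cyclohexa-1,3-diene-1-carbaldehyde | O=CC1=CC=C[C@@H](OC(=O)c2ccccc2)[C@@H]1O[Si](CC)(CC)CC
F8 | step 7 | (1R,6R)-5-(hydroxymethyl)-6-[(triethylsilyl)oxy]cyclohexa-2,4-dien-1-yl benzoate | OCC1=CC=C[C@@H](OC(=O)c2ccccc2)[C@@H]1O[Si](CC)(CC)CC
F9 | step 7 | {(5R,6R)-5-(benzoyloxy)-6-[(triethylsilyl)oxy]cyclohexa-1,3-dien-1-yl}methyl benzoate | O=C(OCC1=CC=C[C@@H](OC(=O)c2ccccc2)[C@@H]1O[Si](CC)(CC)CC)c1ccccc1
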